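**Retrosynthetic overview**
- The target comes from global MOM removal, preceded by ortho-lithiation/formylation of the protected resorcinol ring and by substrate-controlled reduction of a ring A 3-ketone (sets the carbinol).
- Ring A is closed last by McMurry coupling of a keto-aldehyde (fixes the C1=C10 double bond); the aldehyde comes from anti-Markovnikov Wacker oxidation of a vinyl group.
- The C9 quaternary centre comes from benzylation then axial methylation of the ring B ketone; the arylmethyl bromide is made from 3,5-dihydroxybenzyl alcohol.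
- The key C3–C4 bond (gem-dimethyl quaternary carbon) is formed by anionic oxy-Cope rearrangement of the homoaldol adduct of (R)-pulegone and allyl N,N-diisopropylcarbamate.
- Ring order: ring B and C8 are bought in pulegone, the arene is attached at C9, ring A is formed last.

Assumption: the target is taken exactly as the SMILES gives it, (3R,5R,8R,9S) in drimane-type numbering (ring A = C1–C5, C10; ring B = C5–C10; C11 = benzylic CH2), which is used in the comments.
Abbreviations: Ar = 2,6-bis(methoxymethoxy)-4-[(methoxymethoxy)methyl]phenyl; Cb = C(O)N(iPr)2; MOM = CH2OCH3.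

**Step 1**
Reactants: 1 3,5-dihydroxybenzyl alcohol
Product: 2 1,3-bis(methoxymethoxy)-5-[(methoxymethoxy)methyl]benzene
Conditions: NaH, MOMCl, DMF, 0 → 25 °C
Reagents that add atoms: chloromethyl methyl ether (MOMCl), COCCl
Why: Williamson O-alkylation of both phenoxides and the benzylic alkoxide installs acetal protecting groups that survive the basic and reductive steps, direct both later ortho-lithiations and leave together at the end.

**Step 2**
Reactants: 2 1,3-bis(methoxymethoxy)-5-[(methoxymethoxy)methyl]benzene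
Product: 4 {2,6-bis(methoxymethoxy)-4-[(methoxymethoxy)methyl]phenyl}methanol, via aryllithium 3 (not isolated)
Conditions: n-BuLi, TMEDA, THF, 0 °C; (CH2O)n, 0 → 25 °C
Reagents that add atoms: formaldehyde (from paraformaldehyde), C=O
Why: Directed ortho-metalation takes place at the ring carbon flanked by two OMOM groups, and the aryllithium adds to formaldehyde (hydroxymethylation).

**Step 3**
Reactants: 4 {2,6-bis(methoxymethoxy)-4-[(methoxymethoxy)methyl]phenyl}methanol
Product: 5 2-(bromomethyl)-1,3-bis(methoxymethoxy)-5-[(methoxymethoxy)methyl]benzene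
Conditions: CBr4, PPh3, CH2Cl2, 0 °C (used crude)
Reagents that add atoms: carbon tetrabromide, BrC(Br)(Br)Br
Why: The Appel reaction converts the benzylic alcohol to the bromide under neutral conditions that leave the MOM acetals intact.

**Step 4**
Reactants: 6 (R)-(+)-pulegone; 7 allyl N,N-diisopropylcarbamate
Product: 10 (Z)-3-[(1S,5R)-1-hydroxy-5-methyl-2-(propan-2-ylidene)cyclohexyl]prop-1-en-1-yl N,N-diisopropylcarbamate, via lithiated carbamate 8 (not isolated), via allyltitanium reagent 9 (not isolated)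
Conditions: 7, s-BuLi, TMEDA, Et2O, −78 °C; ClTi(OiPr)3, −78 °C; 6, −78 → −20 °C
Reagents that add atoms: none
Why: Hoppe homoaldol reaction: the α-titanated allyl carbamate adds 1,2 to the ketone through its γ-carbon (six-membered transition state) to give the (Z)-enol carbamate, the 1,5-dien-3-ol needed for step 5; the new carbinol centre (axial delivery expected) is destroyed in the next step.

**Step 5**
Reactants: 10 (Z)-3-[(1S,5R)-1-hydroxy-5-methyl-2-(propan-2-ylidene)cyclohexyl]prop-1-en-1-yl N,N-diisopropylcarbamate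
Product: 13 (3S)-2-methyl-2-[(1S,4R)-4-methyl-2-oxocyclohexyl]pent-4-en-3-yl N,N-diisopropylcarbamate, via potassium alkoxide 11 (not isolated), via potassium enolate 12 (not isolated)
Conditions: KH, 18-crown-6, THF, 0 → 25 °C; then MeOH, 25 °C
Reagents that add atoms: none
Why: Anionic oxy-Cope [3,3]-sigmatropic rearrangement forges the bond between the carbamate-bearing carbon and the isopropylidene carbon (the gem-dimethyl quaternary carbon) and unveils the ketone as its enolate; protonation and methoxide equilibration place the new α-substituent equatorial and trans to the ring methyl (menthone-type, set by the pulegone centre, about 6:1 by analogy with 8-phenylmenthone), while the carbamate-bearing centre (S expected from a chair transition state) is erased in step 11.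

**Step 6**
Reactants: 13 (3S)-2-methyl-2-[(1S,4R)-4-methyl-2-oxocyclohexyl]pent-4-en-3-yl N,N-diisopropylcarbamate; 5 2-(bromomethyl)-1,3-bis(methoxymethoxy)-5-[(methoxymethoxy)methyl]benzene
Product: 15 (3S)-2-[(1S,3R,4R)-3-(ArCH2)-4-methyl-2-oxocyclohexyl]-2-methylpent-4-en-3-yl N,N-diisopropylcarbamate, via lithium enolate 14 (not isolated)
Conditions: LiN(iPr)2, THF, −78 °C; 5, −78 → −20 °C
Reagents that add atoms: none
Why: Kinetic deprotonation occurs at the unhindered α-CH2 rather than at the methine next to the quaternary carbon, and the enolate is benzylated by SN2 reaction; the configuration of the new centre does not matter because it is re-enolised in step 7.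

**Step 7**
Reactants: 15 (3S)-2-[(1S,3R,4R)-3-(ArCH2)-4-methyl-2-oxocyclohexyl]-2-methylpent-4-en-3-yl N,N-diisopropylcarbamate
Product: 17 (3S)-2-[(1S,3S,4R)-3-(ArCH2)-3,4-dimethyl-2-oxocyclohexyl]-2-methylpent-4-en-3-yl N,N-diisopropylcarbamate, via lithium enolate 16 (not isolated)
Conditions: LiN(iPr)2, THF, −78 → 0 °C; MeI, DMPU, −78 → 0 °C
Reagents that add atoms: iodomethane, CI
Why: Enolate alkylation: the tetrasubstituted enolate is locked by its two equatorial ring substituents, so MeI enters axially on the face of the neighbouring ring methyl, giving the C9 quaternary centre with the two methyls cis and the arylmethyl group equatorial.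

**Step 8**
Reactants: 17 (3S)-2-[(1S,3S,4R)-3-(ArCH2)-3,4-dimethyl-2-oxocyclohexyl]-2-methylpent-4-en-3-yl N,N-diisopropylcarbamate
Product: 18 (3S)-2-[(1S,3S,4R)-3-(ArCH2)-3,4-dimethyl-2-oxocyclohexyl]-2-methyl-5-oxopentan-3-yl N,N-diisopropylcarbamate
Conditions: PdCl2(PhCN)2 (cat.), CuCl2·2H2O (cat.), AgNO2 (cat.), O2 (1 atm), t-BuOH/MeNO2, 25 °C
Reagents that add atoms: dioxygen, O=O
Why: Nitrite-modified, aldehyde-selective Wacker oxidation: the allylic carbamate oxygen and the neopentyl environment steer oxygen to the terminal carbon.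

**Step 9**
Reactants: 18 (3S)-2-[(1S,3S,4R)-3-(ArCH2)-3,4-dimethyl-2-oxocyclohexyl]-2-methyl-5-oxopentan-3-yl N,N-diisopropylcarbamate
Product: 19 (2S,5S,6R,8aR)-5-(ArCH2)-1,1,5,6-tetramethyl-1,2,3,5,6,7,8,8a-octahydronaphthalen-2-yl N,N-diisopropylcarbamate
Conditions: TiCl3(DME)1.5, Zn–Cu, DME, reflux, slow addition
Reagents that add atoms: none
Why: Intramolecular McMurry coupling joins the aldehyde and ketone carbons with loss of both oxygens, closing ring A with the double bond fixed between C1 and C10 and leaving the neighbouring stereocentres untouched.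

**Step 10**
Reactants: 19 (2S,5S,6R,8aR)-5-(ArCH2)-1,1,5,6-tetramethyl-1,2,3,5,6,7,8,8a-octahydronaphthalen-2-yl N,N-diisopropylcarbamate
Product: 20 (2S,5S,6R,8aR)-5-(ArCH2)-1,1,5,6-tetramethyl-1,2,3,5,6,7,8,8a-octahydronaphthalen-2-ol
Conditions: LiAlH4, THF, reflux
Reagents that add atoms: none
Why: Hydride reduction cleaves the hindered carbamate to the free secondary alcohol; the MOM acetals and the trisubstituted alkene are inert.

**Step 11**
Reactants: 20 (2S,5S,6R,8aR)-5-(ArCH2)-1,1,5,6-tetramethyl-1,2,3,5,6,7,8,8a-octahydronaphthalen-2-ol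
Product: 21 (5S,6R,8aR)-5-(ArCH2)-1,1,5,6-tetramethyl-1,5,6,7,8,8a-hexahydronaphthalen-2(3H)-one
Conditions: Dess–Martin periodinane, CH2Cl2, 0 → 25 °C
Reagents that add atoms: none
Why: Dess–Martin oxidation under neutral conditions gives the β,γ-unsaturated ketone without moving the double bond into conjugation and removes the carbinol centre whose configuration was not controlled.

**Step 12**
Reactants: 21 (5S,6R,8aR)-5-(ArCH2)-1,1,5,6-tetramethyl-1,5,6,7,8,8a-hexahydronaphthalen-2(3H)-one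
Product: 22 (2R,5S,6R,8aR)-5-(ArCH2)-1,1,5,6-tetramethyl-1,2,3,5,6,7,8,8a-octahydronaphthalen-2-ol
Conditions: LiBH(s-Bu)3, THF, −78 °C
Reagents that add atoms: none
Why: Substrate-controlled ketone reduction: the bulky hydride attacks the carbonyl next to the gem-dimethyl carbon along the equatorial trajectory (as in 4,4-dimethyl-3-keto triterpenoids), giving the axial alcohol cis to the ring-fusion hydrogen, the R carbinol.

**Step 13**
Reactants: 22 (2R,5S,6R,8aR)-5-(ArCH2)-1,1,5,6-tetramethyl-1,2,3,5,6,7,8,8a-octahydronaphthalen-2-ol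
Product: 24 3-{[(1S,2R,4aR,6R)-6-hydroxy-1,2,5,5-tetramethyl-1,2,3,4,4a,5,6,7-octahydronaphthalen-1-yl]methyl}-2,4-bis(methoxymethoxy)-6-[(methoxymethoxy)methyl]benzaldehyde, via dilithio species 23 (not isolated)
Conditions: s-BuLi, TMEDA, THF, −78 → −40 °C; DMF, −78 → 0 °C
Reagents that add atoms: N,N-dimethylformamide, CN(C)C=O
Why: After O-lithiation of the alcohol, directed ortho-metalation occurs at the ring carbon between OMOM and CH2OMOM (the two such carbons are equivalent) and the aryllithium is formylated by DMF.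

**Step 14**
Reactants: 24 3-{[(1S,2R,4aR,6R)-6-hydroxy-1,2,5,5-tetramethyl-1,2,3,4,4a,5,6,7-octahydronaphthalen-1-yl]methyl}-2,4-bis(methoxymethoxy)-6-[(methoxymethoxy)methyl]benzaldehyde
Product: 25 2,4-dihydroxy-6-(hydroxymethyl)-3-{[(1S,2R,4aR,6R)-6-hydroxy-1,2,5,5-tetramethyl-1,2,3,4,4a,5,6,7-octahydronaphthalen-1-yl]methyl}benzaldehyde
Conditions: 3 M HCl (aq), THF, 40 °C
Reagents that add atoms: none
Why: Acid-catalysed acetal hydrolysis removes the three MOM groups under conditions too mild to protonate the hindered trisubstituted alkene (which would let a phenol cyclise onto C10).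

**Compound list**
1 | 3,5-dihydroxybenzyl alcohol | OCc1cc(O)cc(O)c1 | starting material
2 | 1,3-bis(methoxymethoxy)-5-[(methoxymethoxy)methyl]benzene | COCOCc1cc(OCOC)cc(OCOC)c1 | intermediate
3 | 2,6-bis(methoxymethoxy)-4-[(methoxymethoxy)methyl]phenyllithium (not isolated) | COCOCc1cc(OCOC)c([Li])c(OCOC)c1 | intermediate
4 | {2,6-bis(methoxymethoxy)-4-[(methoxymethoxy)methyl]phenyl}methanol | COCOCc1cc(OCOC)c(CO)c(OCOC)c1 | intermediate
5 | 2-(bromomethyl)-1,3-bis(methoxymethoxy)-5-[(methoxymethoxy)methyl]benzene (ArCH2Br) | COCOCc1cc(OCOC)c(CBr)c(OCOC)c1 | intermediate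
6 | (R)-(+)-pulegone, (5R)-5-methyl-2-(propan-2-ylidene)cyclohexan-1-one | C[C@@H]1CCC(=C(C)C)C(=O)C1 | starting material
7 | allyl N,N-diisopropylcarbamate | C=CCOC(=O)N(C(C)C)C(C)C | starting material
8 | 1-lithioprop-2-en-1-yl N,N-diisopropylcarbamate (not isolated) | [Li]C(C=C)OC(=O)N(C(C)C)C(C)C | intermediate
9 | [1-(N,N-diisopropylcarbamoyloxy)prop-2-en-1-yl]Ti(OiPr)3 (not isolated) | CC(C)O[Ti](OC(C)C)(OC(C)C)C(C=C)OC(=O)N(C(C)C)C(C)C | intermediate
10 | (Z)-3-[(1S,5R)-1-hydroxy-5-methyl-2-(propan-2-ylidene)cyclohexyl]prop-1-en-1-yl N,N-diisopropylcarbamate | C[C@@H]1CCC(=C(C)C)[C@@](O)(C/C=C\OC(=O)N(C(C)C)C(C)C)C1 | intermediate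
11 | potassium alkoxide of 10 (not isolated) | C[C@@H]1CCC(=C(C)C)[C@@]([O-])(C/C=C\OC(=O)N(C(C)C)C(C)C)C1.[K+] | intermediate
12 | potassium enolate of 13, double bond to the side-chain-bearing ring carbon (not isolated) | C[C@@H]1CCC(C(C)(C)[C@@H](OC(=O)N(C(C)C)C(C)C)C=C)=C([O-])C1.[K+] | intermediate
13 | (3S)-2-methyl-2-[(1S,4R)-4-methyl-2-oxocyclohexyl]pent-4-en-3-yl N,N-diisopropylcarbamate | C[C@@H]1CC[C@@H](C(C)(C)[C@@H](OC(=O)N(C(C)C)C(C)C)C=C)C(=O)C1 | intermediate
14 | lithium enolate of 13 toward the ring CH2 (not isolated) | C[C@@H]1CC[C@@H](C(C)(C)[C@@H](OC(=O)N(C(C)C)C(C)C)C=C)C([O-])=C1.[Li+] | intermediate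
15 | (3S)-2-[(1S,3R,4R)-3-(ArCH2)-4-methyl-2-oxocyclohexyl]-2-methylpent-4-en-3-yl N,N-diisopropylcarbamate (axial-benzylation epimer drawn; both epimers converge in step 7) | C[C@@H]1CC[C@@H](C(C)(C)[C@@H](OC(=O)N(C(C)C)C(C)C)C=C)C(=O)[C@@H]1Cc1c(OCOC)cc(COCOC)cc1OCOC | intermediate
16 | lithium enolate of 15, tetrasubstituted (not isolated) | C[C@@H]1CC[C@@H](C(C)(C)[C@@H](OC(=O)N(C(C)C)C(C)C)C=C)C([O-])=C1Cc1c(OCOC)cc(COCOC)cc1OCOC.[Li+] | intermediate
17 | (3S)-2-[(1S,3S,4R)-3-(ArCH2)-3,4-dimethyl-2-oxocyclohexyl]-2-methylpent-4-en-3-yl N,N-diisopropylcarbamate | C[C@@H]1CC[C@@H](C(C)(C)[C@@H](OC(=O)N(C(C)C)C(C)C)C=C)C(=O)[C@@]1(C)Cc1c(OCOC)cc(COCOC)cc1OCOC | intermediate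
18 | (3S)-2-[(1S,3S,4R)-3-(ArCH2)-3,4-dimethyl-2-oxocyclohexyl]-2-methyl-5-oxopentan-3-yl N,N-diisopropylcarbamate | C[C@@H]1CC[C@@H](C(C)(C)[C@@H](OC(=O)N(C(C)C)C(C)C)CC=O)C(=O)[C@@]1(C)Cc1c(OCOC)cc(COCOC)cc1OCOC | intermediate
19 | (2S,5S,6R,8aR)-5-(ArCH2)-1,1,5,6-tetramethyl-1,2,3,5,6,7,8,8a-octahydronaphthalen-2-yl N,N-diisopropylcarbamate | C[C@@H]1CC[C@@H]2C(=CC[C@H](OC(=O)N(C(C)C)C(C)C)C2(C)C)[C@@]1(C)Cc1c(OCOC)cc(COCOC)cc1OCOC | intermediate
20 | (2S,5S,6R,8aR)-5-(ArCH2)-1,1,5,6-tetramethyl-1,2,3,5,6,7,8,8a-octahydronaphthalen-2-ol | C[C@@H]1CC[C@@H]2C(=CC[C@H](O)C2(C)C)[C@@]1(C)Cc1c(OCOC)cc(COCOC)cc1OCOC | intermediate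
21 | (5S,6R,8aR)-5-(ArCH2)-1,1,5,6-tetramethyl-1,5,6,7,8,8a-hexahydronaphthalen-2(3H)-one | C[C@@H]1CC[C@@H]2C(=CCC(=O)C2(C)C)[C@@]1(C)Cc1c(OCOC)cc(COCOC)cc1OCOC | intermediate
22 | (2R,5S,6R,8aR)-5-(ArCH2)-1,1,5,6-tetramethyl-1,2,3,5,6,7,8,8a-octahydronaphthalen-2-ol | C[C@@H]1CC[C@@H]2C(=CC[C@@H](O)C2(C)C)[C@@]1(C)Cc1c(OCOC)cc(COCOC)cc1OCOC | intermediate
23 | lithium alkoxide of 22 carrying the aryllithium between OMOM and CH2OMOM (not isolated) | C[C@@H]1CC[C@@H]2C(=CC[C@@H]([O-])C2(C)C)[C@@]1(C)Cc1c(OCOC)cc(COCOC)c([Li])c1OCOC.[Li+] | intermediate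
24 | 3-{[(1S,2R,4aR,6R)-6-hydroxy-1,2,5,5-tetramethyl-1,2,3,4,4a,5,6,7-octahydronaphthalen-1-yl]methyl}-2,4-bis(methoxymethoxy)-6-[(methoxymethoxy)methyl]benzaldehyde | C[C@@H]1CC[C@@H]2C(=CC[C@@H](O)C2(C)C)[C@@]1(C)Cc1c(OCOC)cc(COCOC)c(C=O)c1OCOC | intermediate
25 | 2,4-dihydroxy-6-(hydroxymethyl)-3-{[(1S,2R,4aR,6R)-6-hydroxy-1,2,5,5-tetramethyl-1,2,3,4,4a,5,6,7-octahydronaphthalen-1-yl]methyl}benzaldehyde | C[C@@H]1CC[C@@H]2C(=CC[C@@H](O)C2(C)C)[C@@]1(C)Cc1c(O)cc(CO)c(C=O)c1O | target

**Step count**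
Total: 14 steps. Longest linear sequence: 12 steps (steps 1–3, then 6–14); the pulegone branch is 11 steps (4–14).

**Steps most likely to fail, with fallbacks**

Step 5 (anionic oxy-Cope). The alkoxide may fragment by retro-homoaldol instead of forming the hindered quaternary–tertiary bond. The fallback makes the same bond by Lewis-acid conjugate allylation and sets out again from 6: allyltrimethylsilane with TiCl4 (Hosomi–Sakurai), followed by base equilibration, gives (2S,5R)-5-methyl-2-(2-methylpent-4-en-2-yl)cyclohexan-1-one F1. Allylic hydroxylation with catalytic SeO2 and t-BuOOH gives (2S,5R)-2-(3-hydroxy-2-methylpent-4-en-2-yl)-5-methylcyclohexan-1-one F2 as both carbinol epimers. Carbamoylation with ClC(O)N(iPr)2 and pyridine comes back to the route at 13; the epimer mixture at the carbamate carbon is tolerated because that centre is reset in steps 11 and 12.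

Step 7 (quaternary methylation). Deprotonation may compete at the other α-methine, or the facial selectivity may be poor. The fallback builds the quaternary centre first on pulegone, where the isopropylidene blocks the other α-position, and sets out from 6: LiN(iPr)2 and MeI give (5R)-5,6-dimethyl-2-(propan-2-ylidene)cyclohexan-1-one F3. LiN(iPr)2 and 5 then give (5R,6S)-6-(ArCH2)-5,6-dimethyl-2-(propan-2-ylidene)cyclohexan-1-one F4, with the arylmethyl group entering anti to the ring methyl. Homoaldol addition of 7 under the conditions of step 4 gives the tertiary alcohol (Z)-enol carbamate F5, and anionic oxy-Cope rearrangement with kinetic protonation comes back to the route at 17.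

Step 9 (McMurry coupling). The ketone is flanked by a quaternary and a branched tertiary carbon, so aldehyde self-coupling may win. The fallback closes ring A by ring-closing metathesis and sets out from 17: CH2=CHMgBr with CeCl3 adds to the ketone to give the divinyl carbinol F6. Second-generation Hoveyda–Grubbs catalyst closes the cyclohexenol carbamate F7 with loss of ethene. LiAlH4 frees the ene-1,4-diol F8, and MnO2 oxidises the secondary allylic alcohol to the γ-hydroxy enone F9. SmI2 in THF/MeOH removes the tertiary γ-hydroxyl and the dienolate is protonated at the α-carbon, which comes back to the route at 21.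

**Further compounds**
F1 | step 5 | (2S,5R)-5-methyl-2-(2-methylpent-4-en-2-yl)cyclohexan-1-one | C[C@@H]1CC[C@@H](C(C)(C)CC=C)C(=O)C1
F2 | step 5 | (2S,5R)-2-(3-hydroxy-2-methylpent-4-en-2-yl)-5-methylcyclohexan-1-one (both carbinol epimers) | C[C@@H]1CC[C@@H](C(C)(C)C(O)C=C)C(=O)C1
F3 | step 7 | (5R)-5,6-dimethyl-2-(propan-2-ylidene)cyclohexan-1-one (epimers at C6) | C[C@@H]1CCC(=C(C)C)C(=O)C1C
F4 | step 7 | (5R,6S)-6-(ArCH2)-5,6-dimethyl-2-(propan-2-ylidene)cyclohexan-1-one | C[C@@H]1CCC(=C(C)C)C(=O)[C@@]1(C)Cc1c(OCOC)cc(COCOC)cc1OCOC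
F5 | step 7 | (Z)-3-[1-hydroxy-6-(ArCH2)-5,6-dimethyl-2-(propan-2-ylidene)cyclohexyl]prop-1-en-1-yl N,N-diisopropylcarbamate | C[C@@H]1CCC(=C(C)C)[C@@](O)(C/C=C\OC(=O)N(C(C)C)C(C)C)[C@@]1(C)Cc1c(OCOC)cc(COCOC)cc1OCOC
F6 | step 9 | vinyl carbinol from 17: (3S)-2-[3-(ArCH2)-2-ethenyl-2-hydroxy-3,4-dimethylcyclohexyl]-2-methylpent-4-en-3-yl N,N-diisopropylcarbamate | C[C@@H]1CC[C@@H](C(C)(C)[C@@H](OC(=O)N(C(C)C)C(C)C)C=C)C(O)(C=C)[C@@]1(C)Cc1c(OCOC)cc(COCOC)cc1OCOC
F7 | step 9 | 5-(ArCH2)-4a-hydroxy-1,1,5,6-tetramethyl-1,2,4a,5,6,7,8,8a-octahydronaphthalen-2-yl N,N-diisopropylcarbamate | C[C@@H]1CC[C@@H]2C(O)(C=C[C@H](OC(=O)N(C(C)C)C(C)C)C2(C)C)[C@@]1(C)Cc1c(OCOC)cc(COCOC)cc1OCOC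
F8 | step 9 | 5-(ArCH2)-1,1,5,6-tetramethyl-1,2,4a,5,6,7,8,8a-octahydronaphthalene-2,4a-diol | C[C@@H]1CC[C@@H]2C(O)(C=C[C@H](O)C2(C)C)[C@@]1(C)Cc1c(OCOC)cc(COCOC)cc1OCOC
F9 | step 9 | 5-(ArCH2)-4a-hydroxy-1,1,5,6-tetramethyl-4a,5,6,7,8,8a-hexahydronaphthalen-2(1H)-one | C[C@@H]1CC[C@@H]2C(O)(C=CC(=O)C2(C)C)[C@@]1(C)Cc1c(OCOC)cc(COCOC)cc1OCOC
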